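**Retrosynthetic overview**
1. Target 33 ← acid 32 ← C1 alcohol 30; the (E,E)-diene comes from Julia–Kocienski olefination of enal 23 with sulfone 27.
2. The only ring, the 1,2-dioxane, is closed late (step 14) by 6-exo SN2 attack of a C6 tertiary hydroperoxide on a C3 mesylate; inversion turns the syn-aldol array into the 3,4-trans ring.
3. C6–OO ← Co-catalysed Mukaiyama–Isayama hydroperoxysilylation of a 1,1-disubstituted alkene. C6 is not controlled; the epimers are separated after ring closure.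
4. C5–C6 ← Negishi sp3–sp2 coupling of iodide 9 with 2-bromodiene 14 (from 2,3-dibromopropene by Cu-coupling and Zr-carboalumination).
5. C3–C4, with both stereocentres ← intermolecular Evans syn-aldol of propionyl oxazolidinone 4 with aldehyde 3; this is the key fragment union.

Assumption: locants in the text follow the target chain (C1 = ester carbon, C3/C6 = ring carbons bearing O, C12 = benzylic CH2), and ring compounds are named with the target's ring locants.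

**Step 1**
Reactants: 1 propane-1,3-diol
Product: 2 3-{[tert-butyl(diphenyl)silyl]oxy}propan-1-ol
Conditions: NaH (1.0 equiv), THF, 0 °C → rt; TBDPSCl (1.0 equiv)
Reagents that add atoms: tert-butyl(chloro)diphenylsilane, CC(C)(C)[Si](Cl)(c1ccccc1)c1ccccc1
Why: Williamson-type O-silylation of the monosodium alkoxide of the symmetrical diol (McDougal mono-protection) silylates one hydroxyl only.

**Step 2**
Reactants: 2 3-{[tert-butyl(diphenyl)silyl]oxy}propan-1-ol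
Product: 3 3-{[tert-butyl(diphenyl)silyl]oxy}propanal
Conditions: TEMPO (10 mol %), PhI(OAc)2 (1.1 equiv), CH2Cl2, rt
Reagents that add atoms: none
Why: TEMPO/PhI(OAc)2 (oxoammonium) oxidation stops at the aldehyde and tolerates the silyl ether.

**Step 3**
Reactants: 4 (4S)-4-benzyl-3-propanoyl-1,3-oxazolidin-2-one; 3 3-{[tert-butyl(diphenyl)silyl]oxy}propanal
Product: 6 (4S)-4-benzyl-3-[(2S,3R)-5-{[tert-butyl(diphenyl)silyl]oxy}-3-hydroxy-2-methylpentanoyl]-1,3-oxazolidin-2-one, via (Z)-dibutylboron enolate 5 (not isolated)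
Conditions: Bu2BOTf, i-Pr2NEt, CH2Cl2, −78 → 0 °C; then 3, −78 → 0 °C; pH 7 buffer, MeOH, H2O2, 0 °C
Reagents that add atoms: none
Why: Intermolecular Evans syn-aldol: the Z-boron enolate reacts through a Zimmerman–Traxler chair with one face shielded by the (S)-benzyl auxiliary, setting (2S,3R), i.e. target C4 and the syn C3 carbinol.

**Step 4**
Reactants: 6 (4S)-4-benzyl-3-[(2S,3R)-5-{[tert-butyl(diphenyl)silyl]oxy}-3-hydroxy-2-methylpentanoyl]-1,3-oxazolidin-2-one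
Product: 7 (4S)-4-benzyl-3-[(2S,3R)-5-{[tert-butyl(diphenyl)silyl]oxy}-2-methyl-3-[(triethylsilyl)oxy]pentanoyl]-1,3-oxazolidin-2-one
Conditions: TESOTf, 2,6-lutidine, CH2Cl2, −78 °C
Reagents that add atoms: triethylsilyl trifluoromethanesulfonate, CC[Si](CC)(CC)OS(=O)(=O)C(F)(F)F
Why: O-silylation with a silyl triflate and a hindered base protects the C3 hydroxyl without retro-aldol.

**Step 5**
Reactants: 7 (4S)-4-benzyl-3-[(2S,3R)-5-{[tert-butyl(diphenyl)silyl]oxy}-2-methyl-3-[(triethylsilyl)oxy]pentanoyl]-1,3-oxazolidin-2-one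
Product: 8 (2R,3R)-5-{[tert-butyl(diphenyl)silyl]oxy}-2-methyl-3-[(triethylsilyl)oxy]pentan-1-ol
Conditions: LiBH4, MeOH (1 equiv), THF, 0 °C
Reagents that add atoms: none
Why: Reductive cleavage of the N-acyl oxazolidinone with LiBH4 gives the primary alcohol (C5) and releases the auxiliary without touching a stereocentre.

**Step 6**
Reactants: 8 (2R,3R)-5-{[tert-butyl(diphenyl)silyl]oxy}-2-methyl-3-[(triethylsilyl)oxy]pentan-1-ol
Product: 9 tert-butyl({(3R,4S)-5-iodo-4-methyl-3-[(triethylsilyl)oxy]pentyl}oxy)diphenylsilane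
Conditions: I2, PPh3, imidazole, CH2Cl2, 0 °C → rt
Reagents that add atoms: iodine, II
Why: Appel-type iodination substitutes the primary CH2OH by SN2, leaving the neighbouring stereocentres intact.

**Step 7**
Reactants: 10 2,3-dibromoprop-1-ene; 11 ethynylmagnesium bromide
Product: 12 2-bromopent-1-en-4-yne
Conditions: CuBr·SMe2 (5 mol %), THF, 0 °C → rt (11 in excess)
Reagents that add atoms: none
Why: Cu(I)-catalysed allyl–alkynyl coupling at the allylic C–Br (SN2 and SN2′ give the same product); the vinylic C–Br is inert.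

**Step 8**
Reactants: 12 2-bromopent-1-en-4-yne
Product: 14 ethyl (2E)-5-bromo-3-methylhexa-2,5-dienoate, via alkenylalane 13 (not isolated)
Conditions: Me3Al (2 equiv), Cp2ZrCl2 (0.25 equiv), CH2Cl2, 0 °C → rt; then ClCO2Et, 0 °C → rt
Reagents that add atoms: trimethylaluminium, C[Al](C)C; ethyl chloroformate, CCOC(=O)Cl
Why: Negishi Zr-catalysed syn-carboalumination puts CH3 on the internal and Al on the terminal alkyne carbon, and acylation with retention fixes the (E)-trisubstituted C8=C9 alkene.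

**Step 9**
Reactants: 9 tert-butyl({(3R,4S)-5-iodo-4-methyl-3-[(triethylsilyl)oxy]pentyl}oxy)diphenylsilane; 14 ethyl (2E)-5-bromo-3-methylhexa-2,5-dienoate
Product: 16 ethyl (2E,7R,8R)-10-{[tert-butyl(diphenyl)silyl]oxy}-3,7-dimethyl-5-methylidene-8-[(triethylsilyl)oxy]dec-2-enoate, via alkylzinc iodide 15 (not isolated)
Conditions: 9, Zn dust (TMSCl/BrCH2CH2Br-activated), THF, 40 °C; then 14, Pd(dppf)Cl2 (5 mol %), THF, rt → 50 °C
Reagents that add atoms: none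
Why: Knochel zinc insertion then Negishi sp3–sp2 cross-coupling joins C5 to C6 at the vinylic bromide; the ester is tolerated and stereocentres and alkene geometry are untouched.

**Step 10**
Reactants: 16 ethyl (2E,7R,8R)-10-{[tert-butyl(diphenyl)silyl]oxy}-3,7-dimethyl-5-methylidene-8-[(triethylsilyl)oxy]dec-2-enoate
Product: 17 ethyl (2E,7R,8R)-10-{[tert-butyl(diphenyl)silyl]oxy}-8-hydroxy-3,7-dimethyl-5-methylidenedec-2-enoate
Conditions: PPTS (cat.), EtOH, rt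
Reagents that add atoms: none
Why: Acid-catalysed ethanolysis cleaves the secondary triethylsilyl ether much faster than the primary tert-butyldiphenylsilyl ether.

**Step 11**
Reactants: 17 ethyl (2E,7R,8R)-10-{[tert-butyl(diphenyl)silyl]oxy}-8-hydroxy-3,7-dimethyl-5-methylidenedec-2-enoate
Product: 18 ethyl (2E,7R,8R)-10-{[tert-butyl(diphenyl)silyl]oxy}-8-[(methanesulfonyl)oxy]-3,7-dimethyl-5-methylidenedec-2-enoate
Conditions: MsCl, Et3N, CH2Cl2, 0 °C
Reagents that add atoms: methanesulfonyl chloride, CS(=O)(=O)Cl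
Why: O-sulfonylation with retention installs the leaving group at C3.

**Step 12**
Reactants: 18 ethyl (2E,7R,8R)-10-{[tert-butyl(diphenyl)silyl]oxy}-8-[(methanesulfonyl)oxy]-3,7-dimethyl-5-methylidenedec-2-enoate
Product: 19 (3R,4R,8E)-1-{[tert-butyl(diphenyl)silyl]oxy}-10-hydroxy-4,8-dimethyl-6-methylidenedec-8-en-3-yl methanesulfonate
Conditions: DIBAL-H (2.5 equiv), CH2Cl2, −78 °C; Rochelle salt
Reagents that add atoms: none
Why: DIBAL-H 1,2-reduction of the enoate gives the (E)-allylic alcohol, spares the mesylate and silyl ether, and removes a Michael acceptor that could later trap the hydroperoxide.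

**Step 13**
Reactants: 19 (3R,4R,8E)-1-{[tert-butyl(diphenyl)silyl]oxy}-10-hydroxy-4,8-dimethyl-6-methylidenedec-8-en-3-yl methanesulfonate
Product: 20 (3R,4R,6RS,8E)-1-{[tert-butyl(diphenyl)silyl]oxy}-10-hydroxy-4,6,8-trimethyl-6-[(triethylsilyl)peroxy]dec-8-en-3-yl methanesulfonate
Conditions: Co(thd)2 (10 mol %), O2 (1 atm), Et3SiH (2 equiv), ClCH2CH2Cl, rt
Reagents that add atoms: dioxygen, O=O; triethylsilane, CC[SiH](CC)CC
Why: Mukaiyama–Isayama hydroperoxysilylation: Co–H hydrogen-atom transfer to the terminal CH2 of the 1,1-disubstituted alkene (faster than to the trisubstituted one) gives the tertiary C6 radical, trapped by O2 and silylated; C6 forms without control (about 1:1).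

**Step 14**
Reactants: 20 (3R,4R,6RS,8E)-1-{[tert-butyl(diphenyl)silyl]oxy}-10-hydroxy-4,6,8-trimethyl-6-[(triethylsilyl)peroxy]dec-8-en-3-yl methanesulfonate
Product: 22 (2E)-4-[(3S,4R,6R)-3-(2-{[tert-butyl(diphenyl)silyl]oxy}ethyl)-4,6-dimethyl-1,2-dioxan-6-yl]-3-methylbut-2-en-1-ol, via tertiary hydroperoxide 21 (not isolated)
Conditions: HCl (cat.), MeOH, 0 °C; then KOt-Bu (1.05 equiv), 18-crown-6, toluene, 0 °C → rt; SiO2 chromatography
Reagents that add atoms: none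
Why: Intramolecular SN2 alkylation (6-exo-tet) of the hydroperoxide anion on the C3 mesylate with inversion converts the syn-aldol centre into (3S), trans to the 4-methyl; the (6R) epimer is isolated and the (6S) epimer removed by chromatography.

**Step 15**
Reactants: 22 (2E)-4-[(3S,4R,6R)-3-(2-{[tert-butyl(diphenyl)silyl]oxy}ethyl)-4,6-dimethyl-1,2-dioxan-6-yl]-3-methylbut-2-en-1-ol
Product: 23 (2E)-4-[(3S,4R,6R)-3-(2-{[tert-butyl(diphenyl)silyl]oxy}ethyl)-4,6-dimethyl-1,2-dioxan-6-yl]-3-methylbut-2-enal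
Conditions: MnO2 (excess), CH2Cl2, rt
Reagents that add atoms: none
Why: MnO2 oxidises only the allylic alcohol to the (E)-enal under neutral conditions that the dialkyl peroxide tolerates.

**Step 16**
Reactants: 24 (2-bromoethyl)benzene; 25 1-phenyl-1H-tetrazole-5-thiol
Product: 26 1-phenyl-5-[(2-phenylethyl)sulfanyl]-1H-tetrazole
Conditions: K2CO3, acetone, reflux
Reagents that add atoms: none
Why: S-alkylation (SN2) of the acidic tetrazole thiol with the primary bromide.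

**Step 17**
Reactants: 26 1-phenyl-5-[(2-phenylethyl)sulfanyl]-1H-tetrazole
Product: 27 1-phenyl-5-[(2-phenylethyl)sulfonyl]-1H-tetrazole
Conditions: 30% H2O2, (NH4)6Mo7O24·4H2O (cat.), EtOH, 0 °C → rt
Reagents that add atoms: hydrogen peroxide, OO
Why: Molybdate-catalysed peroxide oxidation takes the sulfide to the sulfone.

**Step 18**
Reactants: 27 1-phenyl-5-[(2-phenylethyl)sulfonyl]-1H-tetrazole; 23 (2E)-4-[(3S,4R,6R)-3-(2-{[tert-butyl(diphenyl)silyl]oxy}ethyl)-4,6-dimethyl-1,2-dioxan-6-yl]-3-methylbut-2-enal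
Product: 29 tert-butyl(2-{(3S,4R,6R)-4,6-dimethyl-6-[(2E,4E)-2-methyl-6-phenylhexa-2,4-dien-1-yl]-1,2-dioxan-3-yl}ethoxy)diphenylsilane, via potassium sulfonyl carbanion 28 (not isolated)
Conditions: 27, KHMDS, DME, −60 °C; then 23, −60 °C → rt
Reagents that add atoms: none
Why: Julia–Kocienski olefination: the metalated PT-sulfone adds to the enal and Smiles rearrangement/SO2 loss gives the C10=C11 alkene (E)-selectively; with C1 still an ether there is no acidic site for retro-oxa-Michael.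

**Step 19**
Reactants: 29 tert-butyl(2-{(3S,4R,6R)-4,6-dimethyl-6-[(2E,4E)-2-methyl-6-phenylhexa-2,4-dien-1-yl]-1,2-dioxan-3-yl}ethoxy)diphenylsilane
Product: 30 2-{(3S,4R,6R)-4,6-dimethyl-6-[(2E,4E)-2-methyl-6-phenylhexa-2,4-dien-1-yl]-1,2-dioxan-3-yl}ethan-1-ol
Conditions: TBAF, AcOH (1:1), THF, 0 °C → rt
Reagents that add atoms: none
Why: Buffered fluoride desilylation frees the C1 alcohol; peroxide and diene are inert.

**Step 20**
Reactants: 30 2-{(3S,4R,6R)-4,6-dimethyl-6-[(2E,4E)-2-methyl-6-phenylhexa-2,4-dien-1-yl]-1,2-dioxan-3-yl}ethan-1-ol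
Product: 32 {(3S,4R,6R)-4,6-dimethyl-6-[(2E,4E)-2-methyl-6-phenylhexa-2,4-dien-1-yl]-1,2-dioxan-3-yl}acetic acid, via aldehyde 31 (not isolated)
Conditions: TEMPO (cat.), PhI(OAc)2 (2.5 equiv), MeCN/pH 7 buffer, rt
Reagents that add atoms: water, O
Why: TEMPO/PhI(OAc)2 oxidation in aqueous MeCN takes the primary alcohol through the aldehyde hydrate to the acid under near-neutral conditions compatible with the peroxide and diene.

**Step 21**
Reactants: 32 {(3S,4R,6R)-4,6-dimethyl-6-[(2E,4E)-2-methyl-6-phenylhexa-2,4-dien-1-yl]-1,2-dioxan-3-yl}acetic acid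
Product: 33 methyl {(3S,4R,6R)-4,6-dimethyl-6-[(2E,4E)-2-methyl-6-phenylhexa-2,4-dien-1-yl]-1,2-dioxan-3-yl}acetate
Conditions: TMSCHN2, MeOH/toluene, 0 °C
Reagents that add atoms: (trimethylsilyl)diazomethane, C[Si](C)(C)C=[N+]=[N-]
Why: Neutral methyl esterification with TMS-diazomethane avoids base-induced retro-oxa-Michael of the β-peroxy ester.

**Compound list**
1 | propane-1,3-diol | OCCCO | starting material
2 | 3-{[tert-butyl(diphenyl)silyl]oxy}propan-1-ol | OCCCO[Si](c1ccccc1)(c1ccccc1)C(C)(C)C | intermediate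
3 | 3-{[tert-butyl(diphenyl)silyl]oxy}propanal | O=CCCO[Si](c1ccccc1)(c1ccccc1)C(C)(C)C | intermediate
4 | (4S)-4-benzyl-3-propanoyl-1,3-oxazolidin-2-one | CCC(=O)N1C(=O)OC[C@@H]1Cc1ccccc1 | starting material
5 | (4S)-4-benzyl-3-[(1Z)-1-[(dibutylboranyl)oxy]prop-1-en-1-yl]-1,3-oxazolidin-2-one | C/C=C(\OB(CCCC)CCCC)N1C(=O)OC[C@@H]1Cc1ccccc1 | intermediate (not isolated)
6 | (4S)-4-benzyl-3-[(2S,3R)-5-{[tert-butyl(diphenyl)silyl]oxy}-3-hydroxy-2-methylpentanoyl]-1,3-oxazolidin-2-one | O=C([C@@H](C)[C@H](O)CCO[Si](c1ccccc1)(c1ccccc1)C(C)(C)C)N1C(=O)OC[C@@H]1Cc1ccccc1 | intermediate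
7 | (4S)-4-benzyl-3-[(2S,3R)-5-{[tert-butyl(diphenyl)silyl]oxy}-2-methyl-3-[(triethylsilyl)oxy]pentanoyl]-1,3-oxazolidin-2-one | O=C([C@@H](C)[C@H](O[Si](CC)(CC)CC)CCO[Si](c1ccccc1)(c1ccccc1)C(C)(C)C)N1C(=O)OC[C@@H]1Cc1ccccc1 | intermediate
8 | (2R,3R)-5-{[tert-butyl(diphenyl)silyl]oxy}-2-methyl-3-[(triethylsilyl)oxy]pentan-1-ol | OC[C@@H](C)[C@H](O[Si](CC)(CC)CC)CCO[Si](c1ccccc1)(c1ccccc1)C(C)(C)C | intermediate
9 | tert-butyl({(3R,4S)-5-iodo-4-methyl-3-[(triethylsilyl)oxy]pentyl}oxy)diphenylsilane | IC[C@@H](C)[C@H](O[Si](CC)(CC)CC)CCO[Si](c1ccccc1)(c1ccccc1)C(C)(C)C | intermediate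
10 | 2,3-dibromoprop-1-ene | C=C(Br)CBr | starting material
11 | ethynylmagnesium bromide | C#C[Mg]Br | starting material
12 | 2-bromopent-1-en-4-yne | C=C(Br)CC#C | intermediate
13 | [(1E)-4-bromo-2-methylpenta-1,4-dien-1-yl]dimethylalumane | C[Al](C)/C=C(\C)CC(Br)=C | intermediate (not isolated)
14 | ethyl (2E)-5-bromo-3-methylhexa-2,5-dienoate | CCOC(=O)/C=C(\C)CC(Br)=C | intermediate
15 | {(2S,3R)-5-{[tert-butyl(diphenyl)silyl]oxy}-2-methyl-3-[(triethylsilyl)oxy]pentyl}zinc iodide | I[Zn]C[C@@H](C)[C@H](O[Si](CC)(CC)CC)CCO[Si](c1ccccc1)(c1ccccc1)C(C)(C)C | intermediate (not isolated)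
16 | ethyl (2E,7R,8R)-10-{[tert-butyl(diphenyl)silyl]oxy}-3,7-dimethyl-5-methylidene-8-[(triethylsilyl)oxy]dec-2-enoate | CCOC(=O)/C=C(\C)CC(=C)C[C@@H](C)[C@H](O[Si](CC)(CC)CC)CCO[Si](c1ccccc1)(c1ccccc1)C(C)(C)C | intermediate
17 | ethyl (2E,7R,8R)-10-{[tert-butyl(diphenyl)silyl]oxy}-8-hydroxy-3,7-dimethyl-5-methylidenedec-2-enoate | CCOC(=O)/C=C(\C)CC(=C)C[C@@H](C)[C@H](O)CCO[Si](c1ccccc1)(c1ccccc1)C(C)(C)C | intermediate
18 | ethyl (2E,7R,8R)-10-{[tert-butyl(diphenyl)silyl]oxy}-8-[(methanesulfonyl)oxy]-3,7-dimethyl-5-methylidenedec-2-enoate | CCOC(=O)/C=C(\C)CC(=C)C[C@@H](C)[C@H](OS(C)(=O)=O)CCO[Si](c1ccccc1)(c1ccccc1)C(C)(C)C | intermediate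
19 | (3R,4R,8E)-1-{[tert-butyl(diphenyl)silyl]oxy}-10-hydroxy-4,8-dimethyl-6-methylidenedec-8-en-3-yl methanesulfonate | OC/C=C(\C)CC(=C)C[C@@H](C)[C@H](OS(C)(=O)=O)CCO[Si](c1ccccc1)(c1ccccc1)C(C)(C)C | intermediate
20 | (3R,4R,6RS,8E)-1-{[tert-butyl(diphenyl)silyl]oxy}-10-hydroxy-4,6,8-trimethyl-6-[(triethylsilyl)peroxy]dec-8-en-3-yl methanesulfonate (both C6 epimers) | OC/C=C(\C)CC(C)(OO[Si](CC)(CC)CC)C[C@@H](C)[C@H](OS(C)(=O)=O)CCO[Si](c1ccccc1)(c1ccccc1)C(C)(C)C | intermediate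
21 | (3R,4R,6RS,8E)-1-{[tert-butyl(diphenyl)silyl]oxy}-6-hydroperoxy-10-hydroxy-4,6,8-trimethyldec-8-en-3-yl methanesulfonate (both C6 epimers) | OC/C=C(\C)CC(C)(OO)C[C@@H](C)[C@H](OS(C)(=O)=O)CCO[Si](c1ccccc1)(c1ccccc1)C(C)(C)C | intermediate (not isolated)
22 | (2E)-4-[(3S,4R,6R)-3-(2-{[tert-butyl(diphenyl)silyl]oxy}ethyl)-4,6-dimethyl-1,2-dioxan-6-yl]-3-methylbut-2-en-1-ol | CC(C)(C)[Si](c1ccccc1)(c1ccccc1)OCC[C@@H]1OO[C@@](C)(C/C(C)=C/CO)C[C@H]1C | intermediate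
23 | (2E)-4-[(3S,4R,6R)-3-(2-{[tert-butyl(diphenyl)silyl]oxy}ethyl)-4,6-dimethyl-1,2-dioxan-6-yl]-3-methylbut-2-enal | CC(C)(C)[Si](c1ccccc1)(c1ccccc1)OCC[C@@H]1OO[C@@](C)(C/C(C)=C/C=O)C[C@H]1C | intermediate
24 | (2-bromoethyl)benzene | BrCCc1ccccc1 | starting material
25 | 1-phenyl-1H-tetrazole-5-thiol | Sc1nnnn1-c1ccccc1 | starting material
26 | 1-phenyl-5-[(2-phenylethyl)sulfanyl]-1H-tetrazole | C(Cc1ccccc1)Sc1nnnn1-c1ccccc1 | intermediate
27 | 1-phenyl-5-[(2-phenylethyl)sulfonyl]-1H-tetrazole | O=S(=O)(CCc1ccccc1)c1nnnn1-c1ccccc1 | intermediate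
28 | potassium 2-phenyl-1-[(1-phenyl-1H-tetrazol-5-yl)sulfonyl]ethan-1-ide | [K+].[CH-](Cc1ccccc1)S(=O)(=O)c1nnnn1-c1ccccc1 | intermediate (not isolated)
29 | tert-butyl(2-{(3S,4R,6R)-4,6-dimethyl-6-[(2E,4E)-2-methyl-6-phenylhexa-2,4-dien-1-yl]-1,2-dioxan-3-yl}ethoxy)diphenylsilane | CC(C)(C)[Si](c1ccccc1)(c1ccccc1)OCC[C@@H]1OO[C@@](C)(C/C(C)=C/C=C/Cc2ccccc2)C[C@H]1C | intermediate
30 | 2-{(3S,4R,6R)-4,6-dimethyl-6-[(2E,4E)-2-methyl-6-phenylhexa-2,4-dien-1-yl]-1,2-dioxan-3-yl}ethan-1-ol | OCC[C@@H]1OO[C@@](C)(C/C(C)=C/C=C/Cc2ccccc2)C[C@H]1C | intermediate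
31 | {(3S,4R,6R)-4,6-dimethyl-6-[(2E,4E)-2-methyl-6-phenylhexa-2,4-dien-1-yl]-1,2-dioxan-3-yl}acetaldehyde | O=CC[C@@H]1OO[C@@](C)(C/C(C)=C/C=C/Cc2ccccc2)C[C@H]1C | intermediate (not isolated)
32 | {(3S,4R,6R)-4,6-dimethyl-6-[(2E,4E)-2-methyl-6-phenylhexa-2,4-dien-1-yl]-1,2-dioxan-3-yl}acetic acid | OC(=O)C[C@@H]1OO[C@@](C)(C/C(C)=C/C=C/Cc2ccccc2)C[C@H]1C | intermediate
33 | methyl {(3S,4R,6R)-4,6-dimethyl-6-[(2E,4E)-2-methyl-6-phenylhexa-2,4-dien-1-yl]-1,2-dioxan-3-yl}acetate | COC(=O)C[C@@H]1OO[C@@](C)(C/C(C)=C/C=C/Cc2ccccc2)C[C@H]1C | target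

**Totals**
Total step count: 21. Longest linear sequence: 17 steps (1–6, 9–15, 18–21).

**Three steps most likely to fail**

Step 13 (hydroperoxysilylation). The HAT step must choose the 1,1-disubstituted alkene over the trisubstituted allylic-alcohol alkene, and it gives both C6 epimers by design, so at most half the material is the wanted one. Fallback: it sets out from 19 and comes back at 21. The radical chemistry is replaced by an ionic Markovnikov hydroperoxymercuration. Hg(OAc)2 with ethereal H2O2 in CH2Cl2 at 0 °C adds to the less hindered 1,1-disubstituted alkene (the site preference known from oxymercuration of limonene's isopropenyl group) to give acetoxy{(2RS,4R,5R)-7-{[tert-butyl(diphenyl)silyl]oxy}-2-hydroperoxy-2-[(2E)-4-hydroxy-2-methylbut-2-en-1-yl]-5-[(methanesulfonyl)oxy]-4-methylheptyl}mercury F1. Alkaline NaBH4 at 0 °C then removes mercury to leave hydroperoxide 21, which is cyclised with KOt-Bu/18-crown-6 as in step 14. This fallback does not fix the C6 ratio either.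

Step 14 (SN2 ring closure). Substitution at a secondary, β-branched mesylate by a tertiary hydroperoxide can lose to elimination. Fallback: it sets out from 17 and comes back at 22, making the C3–O bond by reduction of a cyclic peroxyketal instead.
- Dess–Martin oxidation of 17 gives ethyl (2E,7R)-10-{[tert-butyl(diphenyl)silyl]oxy}-3,7-dimethyl-5-methylidene-8-oxodec-2-enoate F2.
- Hydroperoxysilylation under the step 13 conditions gives ethyl (2E,5RS,7R)-10-{[tert-butyl(diphenyl)silyl]oxy}-3,5,7-trimethyl-8-oxo-5-[(triethylsilyl)peroxy]dec-2-enoate F3.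
- HCl/MeOH frees the hydroperoxide, which closes onto the ketone to give ethyl (2E)-4-[(5R)-6-(2-{[tert-butyl(diphenyl)silyl]oxy}ethyl)-6-methoxy-3,5-dimethyl-1,2-dioxan-3-yl]-3-methylbut-2-enoate F4.
- Et3SiH/TMSOTf at −78 °C reduces the peroxycarbenium ion with axial hydride delivery, which puts the side arm equatorial and trans to the 4-methyl. This gives ethyl (2E)-4-[(3S,4R,6R)-3-(2-{[tert-butyl(diphenyl)silyl]oxy}ethyl)-4,6-dimethyl-1,2-dioxan-6-yl]-3-methylbut-2-enoate F5, and the C6 epimers are separated here.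
- DIBAL-H at −78 °C reduces the enoate to 22.

Step 18 (Julia–Kocienski). The enal carries γ-hydrogens next to the peroxide-bearing carbon, so base could open the ring, and E-selectivity with an enal is not guaranteed. Fallback: it sets out from 23 and comes back at 29, building C10=C11 by cross-coupling instead of olefination. The Ohira–Bestmann reagent with K2CO3 in MeOH converts 23 into tert-butyl(2-{(3S,4R,6R)-4,6-dimethyl-6-[(2E)-2-methylpent-2-en-4-yn-1-yl]-1,2-dioxan-3-yl}ethoxy)diphenylsilane F6. Syn-hydrozirconation with Cp2Zr(H)Cl gives chlorido{(1E,3E)-5-[(3S,4R,6R)-3-(2-{[tert-butyl(diphenyl)silyl]oxy}ethyl)-4,6-dimethyl-1,2-dioxan-6-yl]-4-methylpenta-1,3-dien-1-yl}bis(cyclopentadienyl)zirconium F7. ZnCl2 and Pd(PPh3)4 then couple F7 with benzyl bromide to give 29.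

**Further compounds**
F1 | step 13 | acetoxy{(2RS,4R,5R)-7-{[tert-butyl(diphenyl)silyl]oxy}-2-hydroperoxy-2-[(2E)-4-hydroxy-2-methylbut-2-en-1-yl]-5-[(methanesulfonyl)oxy]-4-methylheptyl}mercury | CC(=O)O[Hg]CC(OO)(C/C(C)=C/CO)C[C@@H](C)[C@H](OS(C)(=O)=O)CCO[Si](c1ccccc1)(c1ccccc1)C(C)(C)C
F2 | step 14 | ethyl (2E,7R)-10-{[tert-butyl(diphenyl)silyl]oxy}-3,7-dimethyl-5-methylidene-8-oxodec-2-enoate | CCOC(=O)/C=C(\C)CC(=C)C[C@@H](C)C(=O)CCO[Si](c1ccccc1)(c1ccccc1)C(C)(C)C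
F3 | step 14 | ethyl (2E,5RS,7R)-10-{[tert-butyl(diphenyl)silyl]oxy}-3,5,7-trimethyl-8-oxo-5-[(triethylsilyl)peroxy]dec-2-enoate | CCOC(=O)/C=C(\C)CC(C)(OO[Si](CC)(CC)CC)C[C@@H](C)C(=O)CCO[Si](c1ccccc1)(c1ccccc1)C(C)(C)C
F4 | step 14 | ethyl (2E)-4-[(5R)-6-(2-{[tert-butyl(diphenyl)silyl]oxy}ethyl)-6-methoxy-3,5-dimethyl-1,2-dioxan-3-yl]-3-methylbut-2-enoate | CCOC(=O)/C=C(\C)CC1(C)C[C@@H](C)C(OC)(CCO[Si](c2ccccc2)(c2ccccc2)C(C)(C)C)OO1
F5 | step 14 | ethyl (2E)-4-[(3S,4R,6R)-3-(2-{[tert-butyl(diphenyl)silyl]oxy}ethyl)-4,6-dimethyl-1,2-dioxan-6-yl]-3-methylbut-2-enoate | CC(C)(C)[Si](c1ccccc1)(c1ccccc1)OCC[C@@H]1OO[C@@](C)(C/C(C)=C/C(=O)OCC)C[C@H]1C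
F6 | step 18 | tert-butyl(2-{(3S,4R,6R)-4,6-dimethyl-6-[(2E)-2-methylpent-2-en-4-yn-1-yl]-1,2-dioxan-3-yl}ethoxy)diphenylsilane | CC(C)(C)[Si](c1ccccc1)(c1ccccc1)OCC[C@@H]1OO[C@@](C)(C/C(C)=C/C#C)C[C@H]1C
F7 | step 18 | chlorido{(1E,3E)-5-[(3S,4R,6R)-3-(2-{[tert-butyl(diphenyl)silyl]oxy}ethyl)-4,6-dimethyl-1,2-dioxan-6-yl]-4-methylpenta-1,3-dien-1-yl}bis(cyclopentadienyl)zirconium | CC(C)(C)[Si](c1ccccc1)(c1ccccc1)OCC[C@@H]1OO[C@@](C)(C/C(C)=C/C=C/[Zr](Cl)(C2C=CC=C2)C2C=CC=C2)C[C@H]1C
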